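Target is the peak we want, and each unit of it costs one nucleophile, while each unit of self-condensation product costs two, so we follow how the nucleophile splits between these two paths.

electrophile 20 mM; nucleophile 18.0 mM; free base 22.0 mM; time 25 h

    electrophile + nucleophile → acid set free + target (k1 = 257 /M/h)
    nucleophile + acid set free ⇌ protonated nucleophile, settled at all times (K2 = 18500 /M)
    acid set free + free base ⇌ salt of the base, settled at all times (K3 = 38000 /M)
    nucleophile + target ⇌ idle adduct, settled at all times (K4 = 41 /M)
    2 nucleophile → self-condensation product (k5 = 70.4 /M/h)

* part of the electrophile that has reacted at 25 h
* share of free nucleophile in free nucleophile and protonated nucleophile together, at 25 h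

Reading these charges, the flask holds 0.900 nucleophile per electrophile, so nucleophile is the limiting reagent. Free base stands at 1.10 per electrophile, above the nucleophile charge.

Let e be the electrophile left and n the nucleophile left, both as fractions of the electrophile charge. As a simplification of our own, we count the remaining nucleophile as free, setting aside its protonated form and the idle adduct. The condensation constant, doubled, over the target constant gives the selectivity factor σ = 0.548: nucleophile lost to condensation per nucleophile used for target is σn/e. Time cancels, leaving dn/de = 1 + σn/e, which integrates in closed form.

The electrophile's half-life by the target step alone, the other concentrations as charged, is 0.15 h, short against 25 h, so we take n to zero. That gives e = (1 − (1 − σ)·0.900) raised to 1/(1 − σ), or 0.315, and thus c = 68.5%.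

For the acid, equilibrium constant times starting concentration reads 840 for the free base against 330 for the nucleophile, so we count the acid set free as salt of the base, one per target. The balance of the salt then gives fr = 55.4%.

The forecast gives 72.2% and 52.1%, stepping by hand to the conclusion “By 25 h the nucleophile is therefore exhausted”. Its c stands 3.7 percentage points above ours.

The simulation gives 72.2% and 52.0%, with 0% of the nucleophile left. With condensation struck out, c is 89.8%, close to the charge ratio 0.900. Our σ puts c 21 points below that ratio, and the simulated c of the flask lies 18 points below the run without condensation.

In the neighbour flask with 4.5 mM of nucleophile, the ratio is 0.225, and the same σ gives c = 21.1%. The simulation of that flask gives 21.2%.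

The numbers are invented; the result is computed.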